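Assumption: angelic acid and (R)-2-methylbutanoic acid are bought as such; in every compound the atoms carry longipinane labels (C1 enone C=O, C2=C3-Me, C4 and C11 ring-A bridgeheads, C5, C6 = CMe2, C7–C9 oxygenated carbons, C10 quaternary C-Me).

**Retrosynthetic overview**
1. The C8 ester comes from selective acylation of a C8,C9 cis-diol. The diol comes from OsO4 attack on a ring-B alkene anti to the C7 angelate.
2. Key disconnection: a retro-Tiffeneau–Demjanov step moves the C10–C11 bond back to C10–C1. This unravels the cyclobutane and cyclohexenone into a bridgehead-oxygenated endo-2-aminonorbornene tricycle.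
3. That tricycle comes from one polar intramolecular [4+2] annulation of a 1-siloxycyclopentadiene with a tethered (E)-nitroalkene. C7 is set afterwards by CBS reduction of the only ketone.
4. The nitroalkene comes from radical nitration of a terminal alkene. Quaternary C10 comes from a catalytic asymmetric Mukaiyama–Michael addition of a cyclopentadienyl silyl ether to a vinyl ketone.
5. Ring order: cyclopentenone (bought), then the seven-membered ring and the bicyclo[2.2.1] core together, then ring expansion to the cyclohexenone with simultaneous formation of the cyclobutane.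

**Route**

Step 1
Reactants: 1 prenyl bromide (1-bromo-3-methylbut-2-ene); 2 acrolein
Product: 3 4,4-dimethylhexa-1,5-dien-3-ol (racemic)
Conditions: Zn dust, THF/sat. aq NH4Cl, 0 °C to rt
Reagents that add atoms: none
Why: Barbier-type zinc allylation, in which the prenylzinc species adds 1,2 to acrolein through its γ-carbon (six-membered SE2' transition state) and installs the CMe2–vinyl unit; the racemic carbinol centre is erased in step 2.

Step 2
Reactants: 3 4,4-dimethylhexa-1,5-dien-3-ol
Product: 4 4,4-dimethylhexa-1,5-dien-3-one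
Conditions: activated MnO2 (15 equiv), CH2Cl2, rt
Reagents that add atoms: none
Why: MnO2 oxidation of an allylic alcohol is mild enough for a vinyl ketone that the neighbouring quaternary carbon shields from polymerisation; no stereocentre is involved.

Step 3
Reactants: 5 3-methylcyclopent-2-en-1-one
Product: 6 3,5-dimethylcyclopent-2-en-1-one (racemic)
Conditions: LDA (1.05 equiv), THF, −78 °C; MeI, −78 to −20 °C
Reagents that add atoms: iodomethane, CI
Why: Kinetic α'-deprotonation of a cyclic enone followed by enolate alkylation gives the 5-methyl enone; the racemic centre is planarised in step 4.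

Step 4
Reactants: 6 3,5-dimethylcyclopent-2-en-1-one
Product: 7 (2,4-dimethylcyclopenta-1,4-dien-1-yl)oxytrimethylsilane
Conditions: LDA (1.1 equiv), THF, −78 °C; TMSCl; cold pentane filtration, used at once
Reagents that add atoms: chlorotrimethylsilane, C[Si](C)(C)Cl
Why: A second kinetic α'-deprotonation and O-silylation (silyl enol ether formation) fix the cross-conjugated, achiral, tetrasubstituted enol ether regiochemically.

Step 5
Reactants: 7 (2,4-dimethylcyclopenta-1,4-dien-1-yl)oxytrimethylsilane; 4 4,4-dimethylhexa-1,5-dien-3-one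
Product: 9 (R)-5-(4,4-dimethyl-3-oxohex-5-en-1-yl)-3,5-dimethylcyclopent-2-en-1-one, via silyl enol ether 8 (not isolated)
Conditions: confined chiral imidodiphosphorimidate (IDPi) acid (3 mol %), toluene, −78 °C; then 1 M HCl, THF, 0 °C
Reagents that add atoms: none
Why: Proposed new method: a silylium/chiral-counteranion Mukaiyama–Michael addition that creates the stereocentre on a fully substituted planar nucleophile; the IDPi acid is silylated by 7, the silylium ion activates the s-cis vinyl ketone of 4 as a siloxyallyl cation held inside the confined anion, only one face of the methyl-bearing carbon of 7 can reach the unsubstituted CH2 terminus (C9–C10 bond, quaternary C10 set as R), silyl transfer to the new enolate gives 8 and turns the catalyst over, and racemic 6 converges because 7 is achiral; the closest known reaction type is the IDPi- or disulfonimide-catalysed Mukaiyama–Michael/aldol addition of silyl ketene acetals, where the stereocentre lies on the acceptor.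

Step 6
Reactants: 9 (R)-5-(4,4-dimethyl-3-oxohex-5-en-1-yl)-3,5-dimethylcyclopent-2-en-1-one
Product: 10 (R)-5-[(E)-4,4-dimethyl-6-nitro-3-oxohex-5-en-1-yl]-3,5-dimethylcyclopent-2-en-1-one
Conditions: AgNO2 (3 equiv), TEMPO (1 equiv), 4 Å MS, 1,2-dichloroethane, 70 °C
Reagents that add atoms: silver nitrite, [Ag+].[O-]N=O
Why: Radical nitration of an alkene, in which NO2 radical adds to the terminal carbon of the only non-conjugated alkene and TEMPO removes the β-hydrogen; this gives the (E)-nitroalkene and leaves the enone untouched.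

Step 7
Reactants: 10 (R)-5-[(E)-4,4-dimethyl-6-nitro-3-oxohex-5-en-1-yl]-3,5-dimethylcyclopent-2-en-1-one
Product: 12 tricyclic nitro ketone (bicyclo[2.2.1]hept-2-ene core: bridgehead C1-OTES and C4-H; C2=C3-Me; one-carbon bridge C10 with Me syn to the alkene; chain C9H2-C8H2-C7(=O)-C6Me2 from C10 to exo-C5; NO2 endo on C11), via siloxycyclopentadiene 11 (not isolated)
Conditions: TESOTf (1.15 equiv), Et3N (2 equiv), CH2Cl2, −78 to 0 °C; then toluene, 80 °C
Reagents that add atoms: triethylsilyl trifluoromethanesulfonate, CC[Si](CC)(CC)OS(=O)(=O)C(F)(F)F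
Why: Soft γ-enolisation gives the 5,5-disubstituted 1-siloxycyclopentadiene 11 (no 1,5-H shift possible), which closes onto the nitroalkene in a polar intramolecular Diels–Alder-type annulation (vinylogous Mukaiyama–Michael C4 to C5, then C11 to C1); the tether from C10 dictates the diene face and puts C6 exo, so the E-alkene places NO2 endo and C1, C4, C5 and C11 all follow from C10.

Step 8
Reactants: 12 tricyclic nitro ketone
Product: 13 tricyclic enone (12 with a C8=C9 double bond conjugated to C7=O)
Conditions: IBX (3 equiv), DMSO/fluorobenzene 1:2, 70 °C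
Reagents that add atoms: none
Why: IBX dehydrogenation of a ketone can only run towards C8–C9 because C6 is quaternary; it needs no base, so the α-nitro centre is safe, and quaternary C10 stops over-oxidation.

Step 9
Reactants: 13 tricyclic enone
Product: 14 (7R)-allylic alcohol (13 with C7-OH; other centres unchanged)
Conditions: (S)-Me-CBS (20 mol %), catecholborane (2 equiv), toluene, −78 °C; MeOH, then aq NaHCO3
Reagents that add atoms: none
Why: Corey–Bakshi–Shibata reduction, in which the only carbonyl group lies between a quaternary carbon (large) and a vinyl carbon (small), so the (S)-catalyst sets C7 as R under reagent control; catecholborane at −78 °C leaves the nitro group and the alkenes alone.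

Step 10
Reactants: 14 (7R)-allylic alcohol; 15 angelic acid ((Z)-2-methylbut-2-enoic acid)
Product: 17 C7 angelate of 14, via mixed anhydride 16 (not isolated)
Conditions: 15, 2,4,6-trichlorobenzoyl chloride, Et3N, toluene, rt, 2 h; then 14, 80 °C
Reagents that add atoms: none
Why: Yamaguchi-type mixed-anhydride esterification without DMAP acylates hindered alcohols with angelic acid without Z-to-E isomerisation; C7 keeps its configuration, and C11 can only re-equilibrate to the favoured endo-nitro form.

Step 11
Reactants: 17 C7 angelate of 14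
Product: 18 endo-C11 primary amine (17 with NH2 in place of NO2; OTES kept)
Conditions: Zn dust (20 equiv), AcOH/THF 1:3, rt; aq NaHCO3 work-up
Reagents that add atoms: none
Why: Zn/AcOH reduction of a secondary nitroalkane to the amine proceeds with retention at C11 and spares the ester, the alkenes and the tertiary silyl ether.

Step 12
Reactants: 18 endo-C11 primary amine
Product: 20 (4R,5S,7R,10R,11R)-7-angeloyloxylongipina-2,8-dien-1-one, via diazonium ion 19 (not isolated)
Conditions: NaNO2 (3 equiv), AcOH/H2O/THF 2:1:1, 0 °C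
Reagents that add atoms: none
Why: Tiffeneau–Demjanov-type semipinacol ring expansion, in which the endo C11–N2+ bond of 19 is antiperiplanar (about 155°) only to the C1–C10 bond and the bridgehead oxygen pushes, so C10 migrates with retention to C11 (inversion there) while epoxide closure and the C2 vinyl shift (about 60°) are geometrically shut off; loss of the silyl group gives the conjugated enone, so the cyclopentene becomes the cyclohexenone and the cyclobutane forms in the same event.

Step 13
Reactants: 20 (4R,5S,7R,10R,11R)-7-angeloyloxylongipina-2,8-dien-1-one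
Product: 21 (4R,5S,7S,8S,9S,10R,11R)-7-angeloyloxy-8,9-dihydroxylongipin-2-en-1-one
Conditions: OsO4 (5 mol %), NMO (1.5 equiv), acetone/H2O 5:1, 0 °C to rt
Reagents that add atoms: N-methylmorpholine N-oxide, C[N+]1([O-])CCOCC1; water, O
Why: Catalytic OsO4/NMO syn-dihydroxylation takes the only non-conjugated alkene and attacks anti to the allylic C7 acyloxy group (Kishi model); this sets the cis C8,C9-diol trans to C7.

Step 14
Reactants: 21 (4R,5S,7S,8S,9S,10R,11R)-7-angeloyloxy-8,9-dihydroxylongipin-2-en-1-one; 22 (R)-2-methylbutanoic acid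
Product: 23 (4R,5S,7S,8S,9S,10R,11R)-7-angeloyloxy-9-hydroxy-8-[(R)-2-methylbutanoyloxy]longipin-2-en-1-one (CNP0206166.1)
Conditions: 22 (1.1 equiv), DIC (1.1 equiv), DMAP (10 mol %), CH2Cl2, −20 to 0 °C
Reagents that add atoms: none
Why: Steglich esterification under kinetic control acylates the C8 hydroxyl, because the C9 hydroxyl is neopentylic (next to quaternary C10) and hydrogen-bonded to the C1 carbonyl; the acyl stereocentre comes unchanged from 22.

**Compound list**
1 | prenyl bromide | CC(C)=CCBr | starting material
2 | acrolein | C=CC=O | starting material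
3 | 4,4-dimethylhexa-1,5-dien-3-ol (racemic) | C=CC(O)C(C)(C)C=C | intermediate
4 | 4,4-dimethylhexa-1,5-dien-3-one | C=CC(=O)C(C)(C)C=C | intermediate
5 | 3-methylcyclopent-2-en-1-one | CC1=CC(=O)CC1 | starting material
6 | 3,5-dimethylcyclopent-2-en-1-one (racemic) | CC1=CC(=O)C(C)C1 | intermediate
7 | (2,4-dimethylcyclopenta-1,4-dien-1-yl)oxytrimethylsilane | CC1=CC(O[Si](C)(C)C)=C(C)C1 | intermediate
8 | (Z)-trimethylsilyl enol ether of 9 at C7 (not isolated) | C=CC(C)(C)/C(O[Si](C)(C)C)=C/C[C@]1(C)CC(C)=CC1=O | intermediate
9 | (R)-5-(4,4-dimethyl-3-oxohex-5-en-1-yl)-3,5-dimethylcyclopent-2-en-1-one | C=CC(C)(C)C(=O)CC[C@]1(C)CC(C)=CC1=O | intermediate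
10 | (R)-5-[(E)-4,4-dimethyl-6-nitro-3-oxohex-5-en-1-yl]-3,5-dimethylcyclopent-2-en-1-one | O=[N+]([O-])/C=C/C(C)(C)C(=O)CC[C@]1(C)CC(C)=CC1=O | intermediate
11 | 1-(triethylsilyloxy)-3,5-dimethyl-5-(nitroalkenyl chain)cyclopenta-1,3-diene (not isolated) | O=[N+]([O-])/C=C/C(C)(C)C(=O)CC[C@]1(C)C=C(C)C=C1O[Si](CC)(CC)CC | intermediate
12 | tricyclic nitro ketone (C1-OTES, endo-C11-NO2, C7=O) | O=C1CC[C@@]2(C)[C@]3(O[Si](CC)(CC)CC)C=C(C)[C@H]2[C@@H]([C@H]3[N+](=O)[O-])C1(C)C | intermediate
13 | tricyclic enone (C8=C9, C7=O) | O=C1C=C[C@@]2(C)[C@]3(O[Si](CC)(CC)CC)C=C(C)[C@H]2[C@@H]([C@H]3[N+](=O)[O-])C1(C)C | intermediate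
14 | (7R)-allylic alcohol | O[C@@H]1C=C[C@@]2(C)[C@]3(O[Si](CC)(CC)CC)C=C(C)[C@H]2[C@@H]([C@H]3[N+](=O)[O-])C1(C)C | intermediate
15 | angelic acid | C/C=C(/C)C(=O)O | starting material
16 | angelic 2,4,6-trichlorobenzoic anhydride (not isolated) | C/C=C(/C)C(=O)OC(=O)c1c(Cl)cc(Cl)cc1Cl | intermediate
17 | C7 angelate, endo-C11-NO2, C1-OTES | C/C=C(/C)C(=O)O[C@@H]1C=C[C@@]2(C)[C@]3(O[Si](CC)(CC)CC)C=C(C)[C@H]2[C@@H]([C@H]3[N+](=O)[O-])C1(C)C | intermediate
18 | C7 angelate, endo-C11-NH2, C1-OTES | C/C=C(/C)C(=O)O[C@@H]1C=C[C@@]2(C)[C@]3(O[Si](CC)(CC)CC)C=C(C)[C@H]2[C@@H]([C@H]3N)C1(C)C | intermediate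
19 | endo-C11 diazonium acetate (not isolated) | C/C=C(/C)C(=O)O[C@@H]1C=C[C@@]2(C)[C@]3(O[Si](CC)(CC)CC)C=C(C)[C@H]2[C@@H]([C@H]3[N+]#N)C1(C)C.CC(=O)[O-] | intermediate
20 | (4R,5S,7R,10R,11R)-7-angeloyloxylongipina-2,8-dien-1-one | C/C=C(/C)C(=O)O[C@@H]1C=C[C@@]2(C)[C@@H]3C(=O)C=C(C)[C@H]2[C@@H]3C1(C)C | intermediate
21 | (4R,5S,7S,8S,9S,10R,11R)-7-angeloyloxy-8,9-dihydroxylongipin-2-en-1-one | C/C=C(/C)C(=O)O[C@@H]1[C@@H](O)[C@@H](O)[C@@]2(C)[C@@H]3C(=O)C=C(C)[C@H]2[C@@H]3C1(C)C | intermediate
22 | (R)-2-methylbutanoic acid | CC[C@@H](C)C(=O)O | starting material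
23 | CNP0206166.1 | C/C=C(/C)C(=O)O[C@@H]1[C@@H](OC(=O)[C@H](C)CC)[C@@H](O)[C@@]2(C)[C@@H]3C(=O)C=C(C)[C@H]2[C@@H]3C1(C)C | target

**Step count and risks**
Total step count: 14. Longest linear sequence: 12 (5 to 23, steps 3–14).

Steps most likely to fail:

Step 5 (the proposed new step).
- Face control at a fully substituted nucleophile is unproven.
- Diene 7 can isomerise.
- The first adduct can close onto C3 to give a bicyclic double-Michael product. DBU reopens that product by retro-Michael reaction without touching C10.
- Fallback with known chemistry, from 6 back to 9. LiHMDS/TMEDA and allyl chloroformate turn 6 into allyl 2,4-dimethylcyclopenta-1,4-dien-1-yl carbonate F1. Pd2(dba)3/(S)-t-Bu-PHOX decarboxylative asymmetric allylic alkylation then gives (R)-5-allyl-3,5-dimethylcyclopent-2-en-1-one F2. Nitrite-modified aldehyde-selective Wacker oxidation gives 3-[(R)-1,4-dimethyl-2-oxocyclopent-3-en-1-yl]propanal F3. Zinc prenylation with 1 gives the carbinol (5R)-5-(3-hydroxy-4,4-dimethylhex-5-en-1-yl)-3,5-dimethylcyclopent-2-en-1-one F4 as a mixture of epimers. Dess–Martin oxidation of F4 returns 9. Steps 1, 2, 4 and 5 drop out, so the total rises by one step (15) and the linear sequence by three (15).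

Step 7.
- The closure makes a seven-membered ring.
- Excess TESOTf could silylate the C7 ketone to an enol ether whose geometry cannot cyclise.
- Fallback, from 10 back to 12: the two bonds are made one after the other under anionic control. Catalytic KOt-Bu or DBU in THF closes ring B by a reversible intramolecular vinylogous Michael addition (C4 to C5) and gives the cis-fused hydroazulenone nitroalkane F5. TESOTf/Et3N then forms the silyl nitronate and activates the C1 carbonyl. An intramolecular Henry-type (nitro-Mukaiyama aldol) closure then gives 12, with the nitro group in the thermodynamically preferred endo position.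

Step 12.
- The diazonium ion may leak to solvolysis or to unselective cationic shifts.
- Fallback, from 18 back to 20: the cationic trigger is replaced by an anionic, concerted one. Tf2O and 2,6-lutidine at −78 °C convert the amine into the N,N-bis(trifluoromethylsulfonyl)imide F6. TBAF then unmasks the bridgehead alkoxide, which drives the same antiperiplanar C10 shift and expels triflimide. This is the way 2-hydroxy sulfonates are rearranged (base-induced pinacol-type rearrangement).

Further compounds
F1 | step 5 | allyl 2,4-dimethylcyclopenta-1,4-dien-1-yl carbonate | C=CCOC(=O)OC1=C(C)CC(C)=C1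
F2 | step 5 | (R)-5-allyl-3,5-dimethylcyclopent-2-en-1-one | C=CC[C@]1(C)CC(C)=CC1=O
F3 | step 5 | 3-[(R)-1,4-dimethyl-2-oxocyclopent-3-en-1-yl]propanal | O=CCC[C@]1(C)CC(C)=CC1=O
F4 | step 5 | (5R)-5-(3-hydroxy-4,4-dimethylhex-5-en-1-yl)-3,5-dimethylcyclopent-2-en-1-one (carbinol epimers) | C=CC(C)(C)C(O)CC[C@]1(C)CC(C)=CC1=O
F5 | step 7 | cis-fused hydroazulenone nitroalkane (C4–C5 bond closed, C5-CH2NO2, C1 and C7 ketones) | O=C1CC[C@@]2(C)C(=O)C=C(C)[C@H]2[C@@H](C[N+](=O)[O-])C1(C)C
F6 | step 12 | endo-C11 N,N-bis(trifluoromethylsulfonyl)imide of 18 | C/C=C(/C)C(=O)O[C@@H]1C=C[C@@]2(C)[C@]3(O[Si](CC)(CC)CC)C=C(C)[C@H]2[C@@H]([C@H]3N(S(=O)(=O)C(F)(F)F)S(=O)(=O)C(F)(F)F)C1(C)C
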